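(The runs were generated by integration on assumed constants, noise included.)

I start from a constant the runs can be read for, k in rate = k[electrophile][nucleophile], because the next plate needs to know how long a well must stand before product leads.

| flask | electrophile | nucleophile | free base | remark | time |
|---|---|---|---|---|---|
| summer | 0.043 M | 1 equiv | 2 equiv | run made earlier |  |
| midnight | 0.096 M | 1 equiv | 2 equiv | run made earlier |  |
| autumn | 0.064 M | 1 equiv | 4 equiv | run made earlier |  |
| amber | 0.064 M | 1.00 equiv | 2.00 equiv |  | 4.0 h |
| teal | 0.064 M | 1.00 equiv | 2.00 equiv |  | 6.0 h |

- summer (time / h: product / %, electrophile / %): 0.667: 2.8, 97.6; 1.33: 6.3, 94.4; 2.00: 9.1, 92.9; 2.50: 9.6, 90.0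
- midnight (time / h: product / %, electrophile / %): 0.667: 7.0, 92.8; 1.33: 10.9, 89.5; 2.00: 16.1, 83.8; 2.50: 19.3, 80.0
- autumn (time / h: product / %, electrophile / %): 0.200: 2.5, 97.5; 0.417: 2.1, 97.8; 1.00: 5.7, 93.8; 2.50: 13.0, 85.0

(readings scatter by 1 percentage point)

- the earlier runs were read with a standard deviation of 1 percentage point
- a reading or a percentage of product counts all its forms, free or not

* which of these there is most of at the end, counted by the electrophile in it, amber (product / electrophile)
* which of these there is most of at the end, counted by the electrophile in it, teal (product / electrophile)
* how much there is at the end of the one of these that leads, in percent of the electrophile charged: amber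
* how much there is at the end of the one of these that leads, in percent of the electrophile charged: teal

With equal charges, converted over left grows as k times the charged concentration times the time. The last midnight readings, product 19.3 % and electrophile 80.0 %, give a mean conversion of 19.7 %, so I read k as 1.02 L mol⁻¹ h⁻¹. The same reckoning reads 1.01 L mol⁻¹ h⁻¹ from the summer run, at lower concentration. It reads 1.02 L mol⁻¹ h⁻¹ from the autumn run, with 4 equiv of free base. So I leave the free base at 2.00 equiv, since the k read from the autumn run shows no gain from more.

What I carry is the crossover time, the time at which electrophile and product stand equal in an equimolar flask, one over k times the charged concentration; it is the second-order half-life. At 0.064 M it comes to 15.3 h. The electrophile left is then one over one plus time over crossover time: 79.3 % for amber and 71.9 % for teal. Teal's 6.0 h falls short of the crossover time, so I expect electrophile to lead in both flasks, and I charge them as written.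

The forecast also has electrophile leading, at 80 % in amber and 72.5 % in teal, a little above my figures, and it says “Base therefore has no visible effect”.

Amber ends with 79.8 % electrophile and teal with 72.6 %, electrophile leading in both.

    electrophile + nucleophile → acid set free + product (k = 1.01 L mol⁻¹ h⁻¹)
    nucleophile + acid set free ⇌ protonated nucleophile, settled at all times (K = 39300 L mol⁻¹)
    crystals ⇌ product, rate k3*(cs3 - [product]) while solid is left; crystals form when [product] > cs3 (solubility = 0.930 mM, k = 3.37 h⁻¹)
    acid set free + free base ⇌ salt of the base, settled at all times (K = 99000 L mol⁻¹)

Of the 20.2 % product in amber at 4.00 h, 17.6 % stands as crystals, yet their growth leaves the electrophile unmoved. The crossover time goes on to the neighbour flask, amber with 4.00 equiv of nucleophile. Put into the unequal-charge form of the same second-order law, it gives 38.7 % electrophile left; that flask holds 40.5 % electrophile, with product leading at 59.5 %.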